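I decide to follow the fraction of the charge that is not D, and to read the flask off the epsilon run, which has the same [X] but half the [E].

common to all: Q 31 mM (held)

|  | E | X | remark | time |
|---|---|---|---|---|
| epsilon | 0.13 M | 26 mM | run made earlier |  |
| zeta | 0.52 M | 26 mM | run made earlier |  |
| beta | 0.26 M | 52 mM | run made earlier |  |
| flask | 0.26 M | 26 mM |  | 12 min |

- epsilon (time / min: D / %, L / %): 1.00: 10, 0; 3.00: 37, 0; 5.00: 59, 0; 8.00: 78, 0; 12.0: 91, 0; 15.0: 92, 0
- zeta (time / min: D / %, L / %): 1.00: 10, 0; 3.00: 37, 11; 5.00: 57, 28; 8.00: 78, 53; 12.0: 96, 62; 15.0: 97, 64
- beta (time / min: D / %, L / %): 3.00: 67, 8; 6.00: 89, 33; 8.00: 96, 37; 12.0: 96, 45; 15.0: 104, 41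

(scatter of a reading: 2 percentage points)

- what is said of D includes L
- L is a solid; its amount is given per volume of the solution
- the numbers in the tables scatter by 2 percentage points (one standard deviation)
- at the start none of Q is in solution
- G is what Q becomes in solution

- how much D and L together there is at 12 min, in percent of the E charged
- concentration of G in solution at 12 min, in percent of saturation

Zeta, at 0.52 M of E against epsilon's 0.13 M, reads 78 % at 8.00 min where epsilon reads 78 %, so the fraction left does not follow [E], and the flask and epsilon should run on one curve. Between 3.00 min and 8.00 min epsilon's fraction left falls from 63.0 % to 22.0 %, which gives 0.210 /min, the decay constant of the fraction left, a pseudo-first-order constant at this [X]. Beta, with twice the [X], reads 67 % at 3.00 min, and my constant puts epsilon at 66.5 % at twice that time, so [X] scales the clock. For the flask I carry epsilon's reading at 8.00 min on to 12 min, which leaves 9.48 % and gives y near 90.5 %.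

The forecast says 92 % for y and, for G, 99 % of saturation, the latter on the ground that “A fourfold load does not change the percent rate”; its y stands 1.5 percentage points above mine, against a scatter of 2 points.

The flask gives 91.1 % and 99.9 %, with 33.3 % of L counted inside y, and the limit of solubility does not move y.

    E + X ⇌ X + Z (K = 1.10, k = 0.200 /M/s)
    G + X + Z → X + D (k = 18.0 /M²/s)
    Q ⇌ G, rate k3*(csat - [G]) (kL = 1.90 /s)
    L ⇌ D, rate k4*(cs4 - [D]) while solid is left; crystals form when [D] > cs4 (solubility = 0.150 M, k = 1.10 /s)

In the flask at 12.0 min, the exchange of E with Z, taken by that step alone and both ways together, relaxes with a half-life of 1.16 min, shorter than the 3.29 min half-life that my constant gives for the fraction left. E over Z stands at 2.99 at 6.00 min and 3.00 at 12.0 min. In the neighbour with 0.044 M of X, the same 12 min counts as 20.3 min on epsilon's clock, so 0.210 /min leaves 1.65 %, or y near 98.4 %; that flask gives 98.5 %.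

The readings were computed for an exercise, and the scatter is random.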